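## Structural features

The target is an achiral dihydrochalcone. Ring A is a phloroglucinol core fused through C4a and C8a to a 2,2-dimethyl-3,4-dihydro-2H-pyran (a chroman, O1–C2–C3–C4). Its C6 carries the ketone, flanked by the C5 and C7 hydroxyls, and C8 is the only ring A hydrogen. A CH2CH2 chain links the ketone to ring B, a 4-hydroxyphenyl ring with a 3-methylbut-2-enyl (prenyl) group ortho to the hydroxyl. There is no stereocentre and no stereogenic alkene, so every selectivity question is one of site or chemoselectivity. The fragile elements are the trisubstituted prenyl alkene beside a phenol (acid closes it to a second chroman; hydrogenation and electrophiles attack it), the oxidisable polyphenol, and any 2H-chromene met on the way (an acid-sensitive, electron-rich styrene). The real difficulty is that the same C5 unit occurs twice in different states, cyclised on ring A and open on ring B, while the pyran must be fused with O1 on the oxygen para to the ketone (6-acyl, not 8-acyl) and four phenolic oxygens must be told apart. The key step exploits that O1 sits on C8a para to C6 and that the two ring A carbons flanking this oxygen (future C4a and C8) are equivalent as long as O5 and O7 carry the same group. A C5 alkyne unit placed on that single oxygen can therefore build only the correct pyran.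

## Logic of the disconnections

19 to 18: the three phenolic O–CH2 acetal bonds (on O5, O7 and the ring B oxygen) are cut last. All earlier steps then meet only ethers, with never more than one free phenol. The demand on the forward step is release of three phenols without protonating the prenyl alkene next to the ring B oxygen.

18 to 17: the C3–H and C4–H bonds are removed, giving the C3=C4 alkene. A 2H-chromene is the direct output of a propargyl ether rearrangement. The forward step must saturate a cis-disubstituted styrenic alkene and spare the trisubstituted prenyl alkene. It is placed before deprotection so that the acid of the final step meets a chroman and never an acid-sensitive chromene.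

17 to 13: C4–C4a and O1–C2 are cut, leaving an aryl 1,1-dimethylpropargyl ether on the oxygen para to the ketone. Both bonds grow from one oxygen substituent, so the pyran can only be fused at that oxygen. The ring and its quaternary carbon reduce to a C5 alkyne unit. The precursor is deliberately drawn with all three other oxygens as acetals and not as free phenols, for two reasons:
- In a 2,6-dihydroxy ketone only one hydroxyl can be hydrogen-bonded to the carbonyl at a time, so the hydroxyl next to the new allene would not be reliably prevented from closing the ring the wrong way (8-acyl isomer).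
- A free ring B phenol would compete for the propargylic electrophile in the preceding step.
With O5 and O7 capped identically, the two ortho carbons are equivalent, and the only hydroxyl that can appear during the cascade is the one that closes correctly.

13 to 11 and 12: the aryl O–C(CH3)2 bond is cut. The forward step must capture a tertiary propargylic electrophile at oxygen without elimination. Since 11 has exactly one free phenol, no site selectivity is asked of it.

11 to 10: the O–Si bond is cut. The para oxygen is marked from the start with a fluoride-labile silyl group orthogonal to the acetals, so it can be freed alone.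

10 to 8 and 4: the bond between the ring B ipso carbon and the chain β-carbon is cut, with transposition of oxidation level (ketone back to allylic alcohol). One operation joins the halves and delivers the saturated ketone, so no enone reduction is needed. The forward step needs aryl transfer to the terminal alkene carbon, β-hydride elimination of the carbinol hydrogen, and an inert prenyl alkene.

8 to 7: the carbinol–vinyl C–C bond is cut (vinyl nucleophile plus aldehyde). The racemic carbinol centre is erased in the coupling.

7 to 6 to 5: two O–CH2 bonds and then the O–Si bond are cut. The forward order rests on the para hydroxyl of 5 being the most acidic and the only one neither hydrogen-bonded to nor flanked by the aldehyde.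

4 to 3 to 1 and 2: the acetal O–CH2 bond and then the ring B aryl–CH2 (prenyl) bond are cut. The forward C-alkylation must occur at the ortho carbon of a phenoxide and not at oxygen; the para position is blocked by iodine.

## Other disconnections considered

Alternative 1: The cut is the ring A C6–C(=O) bond, with the acyl carbon supplied by a carboxylic acid.
- Forward step: CsF would remove the silyl group of the chroman bis(triflate) A3 and release a triflyloxy aryne. The acid A4 would add through oxygen at the aryne carbon remote from the remaining triflate, and the aryl anion at C6 would take over the acyl group. This would give the ortho-hydroxy ketone A1, accompanied by isomer A2 from the aryne formed on the other side.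
- In favour: the union is convergent and places the complete side chain at C6. The pyran is already saturated, so no alkene has to be reduced beside the prenyl group; on this point it is better than the chosen plan. A1 and A2 would converge on the same diol after hydrolysis of triflate and acetate, so it is equal in final regiochemical outcome.
- Against: the C6 anion sits ortho to a triflate and may expel it (a second aryne) or be protonated by the acid, giving an O-aryl ester without the C–C bond. The aryne may also react with the prenyl alkene of A4 in an ene reaction. A3 needs a multistep preparation in which silicon must be placed at C6 and not C8 of a 5,7-dioxygenated chroman, so the regiochemical problem is moved, not removed.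
- Comparison: both plans reach the same skeleton. The chosen cascade is unimolecular, whereas here three intermolecular events must outrun anion side reactions. With the preparation of A3 and A4 and two final hydrolyses, it is not expected to be shorter.

Alternative 2: The cut is C7–C8, that is, ring A is built on a preformed dihydropyran.
- Forward step: LiN(SiMe3)2 would deprotonate the methyl group on the enol-ether carbon of the acylmalonate A6. The vinylogous carbanion would attack an ester carbonyl (six-membered closure), and loss of methoxide with enolisation would give the aromatic ester A5.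
- In favour: O1 is tied to its carbon before the arene exists, so it is equal to the chosen plan in regiochemical certainty. The pyran is saturated from the outset, so it is better on the reduction issue. The precursors are cheap and acyclic.
- Against: A5 ends in a C6 ester, not the ketone. A hindered, doubly chelated ester would have to be turned into the 3-arylpropanoyl ketone, and the prenylated ring B would still have to be attached. The malonate C–H is far more acidic than the methyl group, so ring closure would have to pass through a dianion attacking an ester that is part of an enolate.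
- Comparison: it supplies only the ring A and pyran half, by anionic condensation instead of a pericyclic cascade, and is clearly longer overall.

Alternative 3: The cut is C3–C4 and O1–C2, a retro-[4+2].
- Forward step: heating the Mannich base A8 would expel the amine to give the ring A ortho-quinone methide. An inverse-demand hetero-Diels–Alder addition of isobutene A9 would give A7, which is identical with 18.
- In favour: A8 is one Mannich step from 11, so the whole front end is shared. The saturated pyran is formed directly, replacing steps 8, 9 and 10 by two steps and removing the alkene chemoselectivity problem; it is better on step economy and on the reduction issue. The same oxygen becomes O1, so it is equal on pyran regiochemistry, and the orientation of addition (oxygen to the disubstituted carbon) is electronically matched.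
- Against: the cycloaddition is intermolecular with an unactivated gaseous alkene (pressure vessel, large excess, high temperature). The quinone methide can equally be captured by the electron-rich prenyl alkene of a second molecule, by the released amine or by itself. Mono-aminomethylation at two equivalent ortho carbons must also be controlled.
- Comparison: the chosen plan spends one more step to obtain a unimolecular ring closure that the prenyl group cannot divert.

Key step: step 9

Remark: the target has no stereocentre; the carbinol carbon of 8 and the sp3 ring carbon of 14 form as racemates and are erased in the same or the next step. Commercial availability of 1, 2, 5 and 12 is assumed.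

## Route

Step 1
Reactants: 1 4-iodophenol; 2 prenyl bromide (1-bromo-3-methylbut-2-ene)
Product: 3 4-iodo-2-(3-methylbut-2-enyl)phenol
Conditions: NaH (1.0 equiv), toluene, 0 °C → rt
Reagents that add atoms: none
Why: Ortho C-alkylation of a phenoxide: in a non-polar solvent the sodium phenoxide reacts as a tight ion pair with oxygen shielded by the cation, so the allylic bromide is attacked by the ortho carbon (SN2, unrearranged prenyl); iodine blocks the para position, and O-prenyl ether and unreacted 1 should be separable by-products.

Step 2
Reactants: 3 4-iodo-2-(3-methylbut-2-enyl)phenol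
Product: 4 4-iodo-1-(methoxymethoxy)-2-(3-methylbut-2-enyl)benzene
Conditions: MOMCl, i-Pr2NEt, CH2Cl2, 0 °C → rt
Reagents that add atoms: chloromethyl methyl ether (MOMCl), COCCl
Why: O-alkylation of the single phenol to its methoxymethyl acetal, which should tolerate palladium, fluoride, base, heat and diimide and leaves with the ring A acetals at the end.

Step 3
Reactants: 5 2,4,6-trihydroxybenzaldehyde
Product: 6 2,6-dihydroxy-4-(triisopropylsilyloxy)benzaldehyde
Conditions: TIPSCl (1.0 equiv), imidazole, CH2Cl2–DMF, −20 → 0 °C
Reagents that add atoms: chlorotriisopropylsilane (TIPSCl), CC(C)[Si](Cl)(C(C)C)C(C)C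
Why: Site-selective O-silylation: the para hydroxyl is the most acidic (vinylogous acid of the aldehyde) and the only one neither hydrogen-bonded to nor flanked by the formyl group, and the bulky silyl chloride should reinforce this preference.

Step 4
Reactants: 6 2,6-dihydroxy-4-(triisopropylsilyloxy)benzaldehyde
Product: 7 2,6-bis(methoxymethoxy)-4-(triisopropylsilyloxy)benzaldehyde
Conditions: NaH, MOMCl, THF, 0 °C → rt
Reagents that add atoms: chloromethyl methyl ether (MOMCl), COCCl
Why: Williamson-type acetalisation of both ortho phenoxides; the strong base breaks the aldehyde chelate that slows the second alkylation, and the hindered triisopropylsilyl ether should survive at this temperature.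

Step 5
Reactants: 7 2,6-bis(methoxymethoxy)-4-(triisopropylsilyloxy)benzaldehyde
Product: 8 rac-1-[2,6-bis(methoxymethoxy)-4-(triisopropylsilyloxy)phenyl]prop-2-en-1-ol
Conditions: CH2=CHMgBr, THF, −78 → 0 °C; aq. NH4Cl
Reagents that add atoms: vinylmagnesium bromide, C=C[Mg]Br
Why: Grignard 1,2-addition to the aldehyde; the carbinol centre forms as a racemate and is destroyed in step 6, and the electron-rich benzylic alcohol is kept away from acid and used directly.

Step 6
Reactants: 8 rac-1-[2,6-bis(methoxymethoxy)-4-(triisopropylsilyloxy)phenyl]prop-2-en-1-ol; 4 4-iodo-1-(methoxymethoxy)-2-(3-methylbut-2-enyl)benzene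
Product: 10 1-[2,6-bis(methoxymethoxy)-4-(triisopropylsilyloxy)phenyl]-3-[4-(methoxymethoxy)-3-(3-methylbut-2-enyl)phenyl]propan-1-one, via enol tautomer 9 (not isolated)
Conditions: Pd(OAc)2 (5 mol %), Bu4NCl, NaHCO3, DMF, 60 °C
Reagents that add atoms: none
Why: Mizoroki–Heck reaction of an allylic alcohol under ligand-free phase-transfer conditions: the arylpalladium species from oxidative addition of 4 to zerovalent palladium adds its aryl group to the terminal alkene carbon, β-hydride elimination of the carbinol hydrogen gives enol 9, and tautomerisation gives the saturated ketone; the trisubstituted prenyl alkene is too hindered to insert, and any silyl loss would only anticipate step 7.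

Step 7
Reactants: 10 1-[2,6-bis(methoxymethoxy)-4-(triisopropylsilyloxy)phenyl]-3-[4-(methoxymethoxy)-3-(3-methylbut-2-enyl)phenyl]propan-1-one
Product: 11 1-[4-hydroxy-2,6-bis(methoxymethoxy)phenyl]-3-[4-(methoxymethoxy)-3-(3-methylbut-2-enyl)phenyl]propan-1-one
Conditions: Bu4NF, AcOH, THF, 0 °C
Reagents that add atoms: none
Why: Fluoride-mediated cleavage of the aryl silyl ether, buffered with acetic acid so that the freed phenoxide is protonated at once; acetals, ketone and prenyl group should be untouched, leaving the para hydroxyl as the only free phenol.

Step 8
Reactants: 11 1-[4-hydroxy-2,6-bis(methoxymethoxy)phenyl]-3-[4-(methoxymethoxy)-3-(3-methylbut-2-enyl)phenyl]propan-1-one; 12 3-chloro-3-methylbut-1-yne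
Product: 13 1-[2,6-bis(methoxymethoxy)-4-(2-methylbut-3-yn-2-yloxy)phenyl]-3-[4-(methoxymethoxy)-3-(3-methylbut-2-enyl)phenyl]propan-1-one
Conditions: CuCl2·2H2O (1 mol %), DBU, MeCN, 0 °C
Reagents that add atoms: none
Why: Copper-catalysed propargylic etherification: the copper acetylide of the tertiary chloride ionises to a stabilised propargyl cation equivalent that the phenoxide captures at the tertiary carbon, a process suited to acidic phenols; with one free hydroxyl no site selectivity is needed, and the low temperature disfavours elimination to the enyne.

Step 9
Reactants: 13 1-[2,6-bis(methoxymethoxy)-4-(2-methylbut-3-yn-2-yloxy)phenyl]-3-[4-(methoxymethoxy)-3-(3-methylbut-2-enyl)phenyl]propan-1-one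
Product: 17 1-[5,7-bis(methoxymethoxy)-2,2-dimethyl-2H-chromen-6-yl]-3-[4-(methoxymethoxy)-3-(3-methylbut-2-enyl)phenyl]propan-1-one, via allenyl cyclohexadienone 14 (not isolated), via ortho-allenylphenol 15 (not isolated), via ortho-quinone methide 16 (not isolated)
Conditions: o-xylene (degassed), 140 °C
Reagents that add atoms: none
Why: This is the known thermal rearrangement of aryl 1,1-dimethylpropargyl ethers to 2,2-dimethyl-2H-chromenes (propargyl Claisen cascade). A [3,3] shift joins the terminal alkyne carbon to one of the two equivalent ring carbons flanking the ether oxygen (the C4–C4a bond) and gives allenyl dienone 14, which enolises to ortho-allenylphenol 15. A 1,5-hydrogen shift from that phenol to the central allene carbon gives the (Z)-ortho-quinone methide 16, whose thermal disrotatory oxa-6π electrocyclisation forms O1–C2 and closes the six-membered pyran ring. No stereocentre remains, because the sp3 ring carbon of 14 is transient and C2 carries two methyl groups. The C–C regiochemistry needs no control because the two ortho carbons are related by the local symmetry of ring A, and the O–C regiochemistry is secured because the only hydroxyl that ever appears is the one born from the ether oxygen, the neighbouring oxygens being acetals. The geminal methyl groups should accelerate the [3,3] shift and steer 15 to the chromene and not to a benzofuran. The prenyl alkene, ketone and acetals should be inert at 140 °C in a neutral hydrocarbon.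

Step 10
Reactants: 17 1-[5,7-bis(methoxymethoxy)-2,2-dimethyl-2H-chromen-6-yl]-3-[4-(methoxymethoxy)-3-(3-methylbut-2-enyl)phenyl]propan-1-one
Product: 18 1-[5,7-bis(methoxymethoxy)-2,2-dimethylchroman-6-yl]-3-[4-(methoxymethoxy)-3-(3-methylbut-2-enyl)phenyl]propan-1-one
Conditions: KO2CN=NCO2K, AcOH, MeOH–CH2Cl2, 0 °C → rt, added in portions
Reagents that add atoms: none
Why: Diimide reduction: diimide generated in the flask transfers two hydrogens in a concerted syn manner at a rate that falls steeply with alkene substitution, so the cis-disubstituted styrenic C3=C4 bond should be reduced ahead of the trisubstituted prenyl alkene; no stereocentre forms, and ketone, acetals and arenes are inert.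

Step 11
Reactants: 18 1-[5,7-bis(methoxymethoxy)-2,2-dimethylchroman-6-yl]-3-[4-(methoxymethoxy)-3-(3-methylbut-2-enyl)phenyl]propan-1-one
Product: 19 1-(5,7-dihydroxy-2,2-dimethylchroman-6-yl)-3-[4-hydroxy-3-(3-methylbut-2-enyl)phenyl]propan-1-one (target)
Conditions: conc. aq. HCl (cat.), MeOH, 40 °C
Reagents that add atoms: none
Why: Acid-catalysed acetal exchange with methanol releases the three phenols; the two acetals flanking the ketone go first (assisted by the carbonyl) and the ring B acetal last, and the low acid strength and temperature are chosen so that the prenyl alkene is not protonated; chroman ether and ketone are stable.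

## Compound list

1 | 4-iodophenol | Oc1ccc(I)cc1 | starting material
2 | prenyl bromide (1-bromo-3-methylbut-2-ene) | CC(C)=CCBr | starting material
3 | 4-iodo-2-(3-methylbut-2-enyl)phenol | CC(C)=CCc1cc(I)ccc1O | intermediate
4 | 4-iodo-1-(methoxymethoxy)-2-(3-methylbut-2-enyl)benzene | CC(C)=CCc1cc(I)ccc1OCOC | intermediate
5 | 2,4,6-trihydroxybenzaldehyde | O=Cc1c(O)cc(O)cc1O | starting material
6 | 2,6-dihydroxy-4-(triisopropylsilyloxy)benzaldehyde | O=Cc1c(O)cc(O[Si](C(C)C)(C(C)C)C(C)C)cc1O | intermediate
7 | 2,6-bis(methoxymethoxy)-4-(triisopropylsilyloxy)benzaldehyde | O=Cc1c(OCOC)cc(O[Si](C(C)C)(C(C)C)C(C)C)cc1OCOC | intermediate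
8 | rac-1-[2,6-bis(methoxymethoxy)-4-(triisopropylsilyloxy)phenyl]prop-2-en-1-ol (racemic) | C=CC(O)c1c(OCOC)cc(O[Si](C(C)C)(C(C)C)C(C)C)cc1OCOC | intermediate
9 | 1-[2,6-bis(methoxymethoxy)-4-(triisopropylsilyloxy)phenyl]-3-[4-(methoxymethoxy)-3-(3-methylbut-2-enyl)phenyl]prop-1-en-1-ol (enol of 10, alkene geometry not defined, not isolated) | CC(C)=CCc1cc(CC=C(O)c2c(OCOC)cc(O[Si](C(C)C)(C(C)C)C(C)C)cc2OCOC)ccc1OCOC | intermediate
10 | 1-[2,6-bis(methoxymethoxy)-4-(triisopropylsilyloxy)phenyl]-3-[4-(methoxymethoxy)-3-(3-methylbut-2-enyl)phenyl]propan-1-one | CC(C)=CCc1cc(CCC(=O)c2c(OCOC)cc(O[Si](C(C)C)(C(C)C)C(C)C)cc2OCOC)ccc1OCOC | intermediate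
11 | 1-[4-hydroxy-2,6-bis(methoxymethoxy)phenyl]-3-[4-(methoxymethoxy)-3-(3-methylbut-2-enyl)phenyl]propan-1-one | CC(C)=CCc1cc(CCC(=O)c2c(OCOC)cc(O)cc2OCOC)ccc1OCOC | intermediate
12 | 3-chloro-3-methylbut-1-yne | CC(C)(Cl)C#C | starting material
13 | 1-[2,6-bis(methoxymethoxy)-4-(2-methylbut-3-yn-2-yloxy)phenyl]-3-[4-(methoxymethoxy)-3-(3-methylbut-2-enyl)phenyl]propan-1-one | CC(C)=CCc1cc(CCC(=O)c2c(OCOC)cc(OC(C)(C)C#C)cc2OCOC)ccc1OCOC | intermediate
14 | rac-1-[2,6-bis(methoxymethoxy)-3-(3-methylbuta-1,2-dienyl)-4-oxocyclohexa-1,5-dienyl]-3-[4-(methoxymethoxy)-3-(3-methylbut-2-enyl)phenyl]propan-1-one (racemic, not isolated) | CC(C)=C=CC1C(=O)C=C(OCOC)C(C(=O)CCc2ccc(OCOC)c(CC=C(C)C)c2)=C1OCOC | intermediate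
15 | 1-[4-hydroxy-2,6-bis(methoxymethoxy)-3-(3-methylbuta-1,2-dienyl)phenyl]-3-[4-(methoxymethoxy)-3-(3-methylbut-2-enyl)phenyl]propan-1-one (not isolated) | CC(C)=C=Cc1c(O)cc(OCOC)c(C(=O)CCc2ccc(OCOC)c(CC=C(C)C)c2)c1OCOC | intermediate
16 | 1-[(3Z)-2,6-bis(methoxymethoxy)-3-(3-methylbut-2-enylidene)-4-oxocyclohexa-1,5-dienyl]-3-[4-(methoxymethoxy)-3-(3-methylbut-2-enyl)phenyl]propan-1-one (not isolated) | CC(C)=C/C=C1\C(=O)C=C(OCOC)C(C(=O)CCc2ccc(OCOC)c(CC=C(C)C)c2)=C1OCOC | intermediate
17 | 1-[5,7-bis(methoxymethoxy)-2,2-dimethyl-2H-chromen-6-yl]-3-[4-(methoxymethoxy)-3-(3-methylbut-2-enyl)phenyl]propan-1-one | CC(C)=CCc1cc(CCC(=O)c2c(OCOC)cc3c(c2OCOC)C=CC(C)(C)O3)ccc1OCOC | intermediate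
18 | 1-[5,7-bis(methoxymethoxy)-2,2-dimethylchroman-6-yl]-3-[4-(methoxymethoxy)-3-(3-methylbut-2-enyl)phenyl]propan-1-one | CC(C)=CCc1cc(CCC(=O)c2c(OCOC)cc3c(c2OCOC)CCC(C)(C)O3)ccc1OCOC | intermediate
19 | 1-(5,7-dihydroxy-2,2-dimethylchroman-6-yl)-3-[4-hydroxy-3-(3-methylbut-2-enyl)phenyl]propan-1-one | CC(C)=CCc1cc(CCC(=O)c2c(O)cc3c(c2O)CCC(C)(C)O3)ccc1O | target

## Step count and risks

Total steps: 11. Longest linear sequence: 9 steps (steps 3 to 11, from 5); the ring B branch (steps 1 and 2) joins at step 6.

Least certain steps:

Step 9 (key step). The most likely failure is thermal fragmentation of the tertiary propargylic ether (elimination back to phenol 11 and the enyne) competing with the [3,3] shift, because the para acyl group lowers the electron density of the ether oxygen. Oligomerisation of the quinone methide at high concentration is a second risk. Fallback: set out from 11 and condense it with 3-methylbut-2-enal under ethylenediammonium diacetate catalysis in refluxing toluene. C-alkylation of the activated ortho carbon and dehydration give the same quinone methide 16, which closes to 17, where the route is rejoined. This makes no new isolable compound (F0), and the regiochemistry is again fixed by the acetal-capped neighbouring oxygens.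

Step 10. The likely failure is over-reduction: the geminal methyl groups next to C3 hinder the approach of diimide, so the rate gap to the prenyl alkene may be too small to stop cleanly at 18. Fallback, changing the order so that the pyran alkene is reduced before ring B is present:
- Set out from 7; Bu4NF with AcOH gives 4-hydroxy-2,6-bis(methoxymethoxy)benzaldehyde F1.
- Etherification with 12 as in step 8 gives 2,6-bis(methoxymethoxy)-4-(2-methylbut-3-yn-2-yloxy)benzaldehyde F2.
- Heating as in step 9 gives 5,7-bis(methoxymethoxy)-2,2-dimethyl-2H-chromene-6-carbaldehyde F3.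
- H2 over Pd/C in EtOAc, with no other alkene present, gives 5,7-bis(methoxymethoxy)-2,2-dimethylchroman-6-carbaldehyde F4.
- Vinylmagnesium bromide gives rac-1-[5,7-bis(methoxymethoxy)-2,2-dimethylchroman-6-yl]prop-2-en-1-ol F5.
- Heck coupling of F5 with 4 as in step 6 rejoins the route at 18.

Step 6. The likely failures are β-hydride elimination toward the benzylic side (arylated allylic alcohol instead of ketone), ionisation of the electron-rich allylic alcohol, or its redox isomerisation without coupling. Fallback: set out from 8 and oxidise it with MnO2 to 1-[2,6-bis(methoxymethoxy)-4-(triisopropylsilyloxy)phenyl]prop-2-en-1-one F6. Convert 4 by Miyaura borylation (B2pin2, PdCl2(dppf), KOAc) into 2-[4-(methoxymethoxy)-3-(3-methylbut-2-enyl)phenyl]-4,4,5,5-tetramethyl-1,3,2-dioxaborolane F7. A Hayashi–Miyaura 1,4-addition of F7 to F6 ([Rh(OH)(cod)]2, dioxane–H2O) rejoins the route at 10.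

Step 11. The likely failure is acid-promoted cyclisation of the prenyl group onto the freed ring B phenol, or addition of methanol across that alkene, before the least labile acetal has gone. Fallback, an acid-free two-stage deprotection: set out from 18 and treat it with Me3SiOTf and 2,2'-bipyridyl in CH2Cl2 at 0 °C to exchange the aryl acetals for silyl ethers, giving 1-[2,2-dimethyl-5,7-bis(trimethylsilyloxy)chroman-6-yl]-3-[3-(3-methylbut-2-enyl)-4-(trimethylsilyloxy)phenyl]propan-1-one F8. Neutral hydrolysis with water rejoins the route at 19.

Step 1. The likely failure is poor C- versus O-selectivity of the ambident phenoxide, together with double alkylation. Fallback, a regiospecific aromatic Claisen route: set out from 1 and etherify it with 12 (CuCl2·2H2O, DBU, MeCN) to 1-iodo-4-(2-methylbut-3-yn-2-yloxy)benzene F9. Semihydrogenation (H2, lead-poisoned Pd/CaCO3, quinoline) gives 1-iodo-4-(2-methylbut-3-en-2-yloxy)benzene F10. Heating in xylene at 130 °C effects the [3,3] shift to the ortho carbon with allylic inversion and rejoins the route at 3.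

## Further compounds

F0 | step 9 | none | none
F1 | step 10 | 4-hydroxy-2,6-bis(methoxymethoxy)benzaldehyde | O=Cc1c(OCOC)cc(O)cc1OCOC
F2 | step 10 | 2,6-bis(methoxymethoxy)-4-(2-methylbut-3-yn-2-yloxy)benzaldehyde | O=Cc1c(OCOC)cc(OC(C)(C)C#C)cc1OCOC
F3 | step 10 | 5,7-bis(methoxymethoxy)-2,2-dimethyl-2H-chromene-6-carbaldehyde | O=Cc1c(OCOC)cc2OC(C)(C)C=Cc2c1OCOC
F4 | step 10 | 5,7-bis(methoxymethoxy)-2,2-dimethylchroman-6-carbaldehyde | O=Cc1c(OCOC)cc2OC(C)(C)CCc2c1OCOC
F5 | step 10 | rac-1-[5,7-bis(methoxymethoxy)-2,2-dimethylchroman-6-yl]prop-2-en-1-ol (racemic) | C=CC(O)c1c(OCOC)cc2OC(C)(C)CCc2c1OCOC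
F6 | step 6 | 1-[2,6-bis(methoxymethoxy)-4-(triisopropylsilyloxy)phenyl]prop-2-en-1-one | C=CC(=O)c1c(OCOC)cc(O[Si](C(C)C)(C(C)C)C(C)C)cc1OCOC
F7 | step 6 | 2-[4-(methoxymethoxy)-3-(3-methylbut-2-enyl)phenyl]-4,4,5,5-tetramethyl-1,3,2-dioxaborolane | CC(C)=CCc1cc(B2OC(C)(C)C(C)(C)O2)ccc1OCOC
F8 | step 11 | 1-[2,2-dimethyl-5,7-bis(trimethylsilyloxy)chroman-6-yl]-3-[3-(3-methylbut-2-enyl)-4-(trimethylsilyloxy)phenyl]propan-1-one | CC(C)=CCc1cc(CCC(=O)c2c(O[Si](C)(C)C)cc3c(c2O[Si](C)(C)C)CCC(C)(C)O3)ccc1O[Si](C)(C)C
F9 | step 1 | 1-iodo-4-(2-methylbut-3-yn-2-yloxy)benzene | C#CC(C)(C)Oc1ccc(I)cc1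
F10 | step 1 | 1-iodo-4-(2-methylbut-3-en-2-yloxy)benzene | C=CC(C)(C)Oc1ccc(I)cc1
A1 | alternative 1 | 4-{3-[7-hydroxy-2,2-dimethyl-5-(trifluoromethylsulfonyloxy)chroman-6-yl]-3-oxopropyl}-2-(3-methylbut-2-enyl)phenyl acetate | CC(C)=CCc1cc(CCC(=O)c2c(O)cc3c(c2OS(=O)(=O)C(F)(F)F)CCC(C)(C)O3)ccc1OC(C)=O
A2 | alternative 1 | 4-{3-[5-hydroxy-2,2-dimethyl-7-(trifluoromethylsulfonyloxy)chroman-6-yl]-3-oxopropyl}-2-(3-methylbut-2-enyl)phenyl acetate | CC(C)=CCc1cc(CCC(=O)c2c(OS(=O)(=O)C(F)(F)F)cc3c(c2O)CCC(C)(C)O3)ccc1OC(C)=O
A3 | alternative 1 | 2,2-dimethyl-6-(trimethylsilyl)chroman-5,7-diyl bis(trifluoromethanesulfonate) | C[Si](C)(C)c1c(OS(=O)(=O)C(F)(F)F)cc2OC(C)(C)CCc2c1OS(=O)(=O)C(F)(F)F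
A4 | alternative 1 | 3-[4-acetoxy-3-(3-methylbut-2-enyl)phenyl]propanoic acid | CC(C)=CCc1cc(CCC(=O)O)ccc1OC(C)=O
A5 | alternative 2 | methyl 5,7-dihydroxy-2,2-dimethylchroman-6-carboxylate | COC(=O)c1c(O)cc2OC(C)(C)CCc2c1O
A6 | alternative 2 | dimethyl 2-[(2,2,6-trimethyl-3,4-dihydro-2H-pyran-5-yl)carbonyl]propanedioate | CC1=C(C(=O)C(C(=O)OC)C(=O)OC)CCC(C)(C)O1
A7 | alternative 3 | 1-[5,7-bis(methoxymethoxy)-2,2-dimethylchroman-6-yl]-3-[4-(methoxymethoxy)-3-(3-methylbut-2-enyl)phenyl]propan-1-one (identical with 18) | CC(C)=CCc1cc(CCC(=O)c2c(OCOC)cc3c(c2OCOC)CCC(C)(C)O3)ccc1OCOC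
A8 | alternative 3 | 1-[3-(dimethylaminomethyl)-4-hydroxy-2,6-bis(methoxymethoxy)phenyl]-3-[4-(methoxymethoxy)-3-(3-methylbut-2-enyl)phenyl]propan-1-one | CC(C)=CCc1cc(CCC(=O)c2c(OCOC)cc(O)c(CN(C)C)c2OCOC)ccc1OCOC
A9 | alternative 3 | 2-methylpropene (isobutene) | CC(C)=C
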